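**Strategy.** The chroman is cut at both bonds that join the arene to the dihydropyran ring, C4–C4a and O1–C8a. The unit C2–C3–C4 with its oxygen then arrives as an open-chain (R)-γ-bromo tertiary alcohol carrying the complete polyprenyl side chain, made from solanesol by Sharpless epoxidation and hydride opening. A Catellani annulation with a 4-iodo-2,3-dimethylphenol silyl ether alkylates the free ortho C–H (C4a) through a transient norbornene-bridged palladacycle and closes the ring by aryl C–O coupling at C8a. It exploits the ortho pair C4a/C8a next to the C8 methyl, which blocks the other ortho site. The C2–O bond is never touched, so C2 stays R.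

Key step: step 6

Remark: commercial all-E solanesol supplies the whole C45 skeleton. In the SMILES of the two organopalladium intermediates of step 6 the phosphine on palladium is not drawn, and the racemic exo,cis-norbornane unit of the palladacycle is shown as one enantiomer.

Step 1
Reactants: 1 solanesol
Product: 2 (2R,3R)-2,3-epoxysolanesol
Conditions: Ti(Oi-Pr)4 (10 mol %), D-(−)-diethyl tartrate (12 mol %), t-BuOOH, 4 Å MS, CH2Cl2, −20 °C
Reagents that add atoms: tert-butyl hydroperoxide, CC(C)(C)OO
Why: Sharpless asymmetric epoxidation: the titanium tartrate binds the allylic hydroxyl, so only the C2=C3 olefin of the nine should be oxidised, and D-(−)-diethyl tartrate delivers oxygen to the face of an E-3-methyl-2-alken-1-ol that gives the (2R,3R) epoxide, which sets C3, the future C2 of the chroman.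

Step 2
Reactants: 2 (2R,3R)-2,3-epoxysolanesol
Product: 3 (R)-1,3-diol
Conditions: NaAlH2(OCH2CH2OMe)2 (Red-Al), THF, 0 °C to rt; aq. potassium sodium tartrate (KNaC4H4O6)
Reagents that add atoms: none
Why: Red-Al reduction of a 2,3-epoxy alcohol: the aluminate bound at the C1 oxygen delivers hydride intramolecularly to C2, which should give the 1,3-diol and leaves the C3–O bond, and with it the R configuration, untouched.

Step 3
Reactants: 3 (R)-1,3-diol
Product: 4 (R)-γ-bromo tertiary alcohol
Conditions: CBr4, PPh3, CH2Cl2, 0 °C
Reagents that add atoms: carbon tetrabromide, BrC(Br)(Br)Br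
Why: Appel reaction: only the unhindered primary hydroxyl should form the alkoxyphosphonium ion and be displaced by bromide (SN2) under neutral conditions, while the tertiary hydroxyl and the olefins stay intact.

Step 4
Reactants: 5 2,3-dimethylphenol
Product: 6 4-iodo-2,3-dimethylphenol
Conditions: NIS, p-TsOH (10 mol %), MeCN, rt
Reagents that add atoms: N-iodosuccinimide, O=C1CCC(=O)N1I
Why: Electrophilic aromatic iodination: the hydroxyl group directs to its para position, which acid-activated N-iodosuccinimide favours over the ortho position in phenols.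

Step 5
Reactants: 6 4-iodo-2,3-dimethylphenol
Product: 7 (4-iodo-2,3-dimethylphenoxy)triisopropylsilane
Conditions: i-Pr3SiCl, imidazole, DMF, rt
Reagents that add atoms: chlorotriisopropylsilane, CC(C)[Si](Cl)(C(C)C)C(C)C
Why: Silylation of the phenol: the bulky silyl ether masks the acidic O–H, which would otherwise be O-alkylated by 4, and should survive carbonate base yet be cleaved by fluoride without harm to the polyene.

Step 6
Reactants: 4 (R)-γ-bromo tertiary alcohol; 7 (4-iodo-2,3-dimethylphenoxy)triisopropylsilane
Product: 10 O-triisopropylsilyl ether of the target chromanol, via aryl-norbornyl palladacycle 8 (not isolated), via ortho-alkylated arylpalladium bromide 9 (not isolated)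
Conditions: Pd(OAc)2 (10 mol %), XPhos (20 mol %), norbornene (1 equiv), Cs2CO3 (3 equiv), 1,4-dioxane, 100 °C
Reagents that add atoms: none
Why: Catellani reaction: zerovalent palladium inserts into the C–I bond of 7, norbornene carbopalladation and ortho C–H palladation give palladacycle 8, which takes up the primary bromide of 4 by oxidative addition to tetravalent palladium and forms the C4–C4a bond by reductive elimination, after which, both ortho sites being filled, norbornene is expelled by β-carbon elimination to leave 9. The tertiary alkoxide then binds divalent palladium, and C–O reductive elimination from the seven-membered aryl(alkoxo)palladium chelate forms O1–C8a and closes the six-membered dihydropyran ring. The closest known reactions are the palladium/norbornene annulations of aryl iodides with epoxides (to dihydrobenzofurans) and with bromoalkylamines (to tetrahydroquinolines), together with the palladium-catalysed intramolecular etherification of aryl halides by tertiary alcohols to 2,2-disubstituted chromans. No stereocenter is formed, and C2 keeps its R configuration because none of its bonds, the C2–O bond included, is broken under these basic, non-ionising conditions. The step needs ortho alkylation before ipso termination and a single alkylation site: the C8 methyl blocks one ortho position and forces norbornene extrusion after one alkylation, the tertiary alkoxide has no carbinol hydrogen for β-hydride elimination, and the trisubstituted chain olefins are too hindered to compete with strained norbornene for the arylpalladium species.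

Step 7
Reactants: 10 O-triisopropylsilyl ether of the target chromanol
Product: 11 plastochromanol-8 (target)
Conditions: Bu4NF, AcOH, THF, 0 °C, under argon
Reagents that add atoms: none
Why: Fluoride-mediated desilylation: the strong Si–F bond drives cleavage of the aryl silyl ether, acetic acid keeps the air-sensitive chromanol protonated, and neither the olefins nor C2 should be affected.

**Compound list**

1 | solanesol, (2E,6E,10E,14E,18E,22E,26E,30E)-3,7,11,15,19,23,27,31,35-nonamethylhexatriaconta-2,6,10,14,18,22,26,30,34-nonaen-1-ol | CC(C)=CCC/C(C)=C/CC/C(C)=C/CC/C(C)=C/CC/C(C)=C/CC/C(C)=C/CC/C(C)=C/CC/C(C)=C/CC/C(C)=C/CO | starting material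

2 | (2R,3R)-2,3-epoxysolanesol (trans epoxide at C2–C3, the other eight olefins unchanged) | CC(C)=CCC/C(C)=C/CC/C(C)=C/CC/C(C)=C/CC/C(C)=C/CC/C(C)=C/CC/C(C)=C/CC/C(C)=C/CC[C@@]1(C)O[C@@H]1CO | intermediate

3 | (3R,6E,10E,14E,18E,22E,26E,30E)-3,7,11,15,19,23,27,31,35-nonamethylhexatriaconta-6,10,14,18,22,26,30,34-octaene-1,3-diol | CC(C)=CCC/C(C)=C/CC/C(C)=C/CC/C(C)=C/CC/C(C)=C/CC/C(C)=C/CC/C(C)=C/CC/C(C)=C/CC[C@@](C)(O)CCO | intermediate

4 | (3R,6E,10E,14E,18E,22E,26E,30E)-1-bromo-3,7,11,15,19,23,27,31,35-nonamethylhexatriaconta-6,10,14,18,22,26,30,34-octaen-3-ol | CC(C)=CCC/C(C)=C/CC/C(C)=C/CC/C(C)=C/CC/C(C)=C/CC/C(C)=C/CC/C(C)=C/CC/C(C)=C/CC[C@@](C)(O)CCBr | intermediate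

5 | 2,3-dimethylphenol | Cc1cccc(O)c1C | starting material

6 | 4-iodo-2,3-dimethylphenol | Cc1c(I)ccc(O)c1C | intermediate

7 | (4-iodo-2,3-dimethylphenoxy)triisopropylsilane | Cc1c(I)ccc(O[Si](C(C)C)(C(C)C)C(C)C)c1C | intermediate

8 | aryl-norbornyl palladacycle (five-membered C,C-palladacycle, exo,cis on norbornane, racemic there; phosphine not drawn) | Cc1c(C)c(O[Si](C(C)C)(C(C)C)C(C)C)cc2c1[C@@H]1[C@H]3CC[C@H](C3)[C@@H]1[Pd]2 | intermediate (not isolated)

9 | ortho-alkylated arylpalladium bromide (palladium on the future C8a, (R)-hydroxyalkyl chain on the future C4a; phosphine not drawn) | CC(C)=CCC/C(C)=C/CC/C(C)=C/CC/C(C)=C/CC/C(C)=C/CC/C(C)=C/CC/C(C)=C/CC/C(C)=C/CC[C@@](C)(O)CCc1cc(O[Si](C(C)C)(C(C)C)C(C)C)c(C)c(C)c1[Pd]Br | intermediate (not isolated)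

10 | (2R)-2,7,8-trimethyl-2-[(3E,7E,11E,15E,19E,23E,27E)-4,8,12,16,20,24,28,32-octamethyltritriaconta-3,7,11,15,19,23,27,31-octaenyl]-6-(triisopropylsilyloxy)chroman | CC(C)=CCC/C(C)=C/CC/C(C)=C/CC/C(C)=C/CC/C(C)=C/CC/C(C)=C/CC/C(C)=C/CC/C(C)=C/CC[C@]1(C)CCc2cc(O[Si](C(C)C)(C(C)C)C(C)C)c(C)c(C)c2O1 | intermediate

11 | plastochromanol-8, (2R)-2,7,8-trimethyl-2-[(3E,7E,11E,15E,19E,23E,27E)-4,8,12,16,20,24,28,32-octamethyltritriaconta-3,7,11,15,19,23,27,31-octaenyl]chroman-6-ol | CC(C)=CCC/C(C)=C/CC/C(C)=C/CC/C(C)=C/CC/C(C)=C/CC/C(C)=C/CC/C(C)=C/CC/C(C)=C/CC[C@]1(C)CCc2cc(O)c(C)c(C)c2O1 | target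

**Totals.** Total step count: 7. Longest linear sequence: 5 steps (steps 1, 2, 3, 6, 7, from solanesol).

**Steps most likely to fail**

Step 6. The ipso C–O reductive elimination of the hindered tertiary alkoxide may lag behind protodepalladation of the arylpalladium species, base-induced oxetane closure or elimination of the bromo alcohol, or olefin migration by adventitious palladium hydride. The fallback sets out from 4, forms the same two ring-fusion bonds stepwise through a quinone, and rejoins at 11, so that steps 4, 5 and 7 fall away. Commercial 1,4-dimethoxy-2,3-dimethylbenzene is brominated (NBS, MeCN) to 1-bromo-2,5-dimethoxy-3,4-dimethylbenzene F1, which is converted (Mg, THF) to the Grignard reagent F2. One equivalent of F2 deprotonates the hydroxyl of 4 and a second alkylates its primary bromide under Li2CuCl4 catalysis (THF, −10 °C) to give the (R)-aryl carbinol F3. Oxidative demethylation with (NH4)2Ce(NO3)6 in MeCN/H2O at 0 °C should give the (R)-hydroxy quinone F4, and Na2S2O4 reduces it to the (R)-hydroquinone carbinol F5. Mild acid (camphorsulfonic acid, benzene, rt) should then close the ring by addition of the tertiary hydroxyl to the protonated hydroquinone ring and loss of the phenolic oxygen as water, the course expected for tocopherol-type hydroquinone carbinols, so that the C2–O bond and the R configuration are kept and 11 is obtained.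

Step 3. The phosphonium reagent may activate the tertiary hydroxyl as well (elimination, or oxetane closure from the primary alkoxyphosphonium ion), and the halogenating medium may attack the electron-rich olefins. The fallback sets out from 3 and rejoins at 4 by a two-stage sulfonylation and displacement: TsCl, pyridine, 0 °C should sulfonylate only the primary hydroxyl to give the primary tosylate F6, and LiBr in acetone at 40 °C displaces it (SN2) to give 4.

Step 2. Hydride delivery may leak to the fully substituted C3, giving the 1,2-diol, or the reduction may stall in aluminium chelates of the waxy C45 alkoxide. The fallback sets out from 2 and rejoins at 3 with the regiochemistry fixed by a different mechanism. I2, PPh3 and imidazole (CH2Cl2, 0 °C) convert 2 to the (2S,3R)-epoxy iodide F7 (same geometry, descriptor at C2 changed by priority). Zn dust in EtOH at reflux effects reductive ring opening to the (R)-tertiary allylic alcohol F8 with the C3–O bond intact. 9-BBN in THF followed by NaOH/H2O2 hydroborates only the monosubstituted vinyl group, anti-Markovnikov, to give 3.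

**Further compounds**

F1 | step 6 | 1-bromo-2,5-dimethoxy-3,4-dimethylbenzene | COc1cc(Br)c(OC)c(C)c1C

F2 | step 6 | (2,5-dimethoxy-3,4-dimethylphenyl)magnesium bromide | COc1cc([Mg]Br)c(OC)c(C)c1C

F3 | step 6 | (R)-aryl carbinol, (3R,6E,10E,14E,18E,22E,26E,30E)-1-(2,5-dimethoxy-3,4-dimethylphenyl)-3,7,11,15,19,23,27,31,35-nonamethylhexatriaconta-6,10,14,18,22,26,30,34-octaen-3-ol | CC(C)=CCC/C(C)=C/CC/C(C)=C/CC/C(C)=C/CC/C(C)=C/CC/C(C)=C/CC/C(C)=C/CC/C(C)=C/CC[C@@](C)(O)CCc1cc(OC)c(C)c(C)c1OC

F4 | step 6 | (R)-hydroxy quinone, 2,3-dimethyl-5-[(3R)-3-hydroxy-3-methyl-polyprenylalkyl]-1,4-benzoquinone | CC(C)=CCC/C(C)=C/CC/C(C)=C/CC/C(C)=C/CC/C(C)=C/CC/C(C)=C/CC/C(C)=C/CC/C(C)=C/CC[C@@](C)(O)CCC1=CC(=O)C(C)=C(C)C1=O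

F5 | step 6 | (R)-hydroquinone carbinol, the 1,4-dihydroxyarene corresponding to F4 | CC(C)=CCC/C(C)=C/CC/C(C)=C/CC/C(C)=C/CC/C(C)=C/CC/C(C)=C/CC/C(C)=C/CC/C(C)=C/CC[C@@](C)(O)CCc1cc(O)c(C)c(C)c1O

F6 | step 3 | primary tosylate of (R)-diol 3 | CC(C)=CCC/C(C)=C/CC/C(C)=C/CC/C(C)=C/CC/C(C)=C/CC/C(C)=C/CC/C(C)=C/CC/C(C)=C/CC[C@@](C)(O)CCOS(=O)(=O)c1ccc(C)cc1

F7 | step 2 | (2S,3R)-1-iodo-2,3-epoxide derived from 2 | CC(C)=CCC/C(C)=C/CC/C(C)=C/CC/C(C)=C/CC/C(C)=C/CC/C(C)=C/CC/C(C)=C/CC/C(C)=C/CC[C@@]1(C)O[C@@H]1CI

F8 | step 2 | (R)-tertiary allylic alcohol, (3R,6E,10E,14E,18E,22E,26E,30E)-3,7,11,15,19,23,27,31,35-nonamethylhexatriaconta-1,6,10,14,18,22,26,30,34-nonaen-3-ol | CC(C)=CCC/C(C)=C/CC/C(C)=C/CC/C(C)=C/CC/C(C)=C/CC/C(C)=C/CC/C(C)=C/CC/C(C)=C/CC[C@@](C)(O)C=C
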